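If you want a quick number for the 0.40 M flask, I would reckon it in mM per hour, not in percent. The question and the runs stand here:

all flasks: gas phase 110 mM (held)
- violet: solid substrate 0.20 M; run made earlier
- blue: solid substrate 0.30 M; run made earlier
- flask: solid substrate 0.40 M; time 2.0 d

| run | time / h | target / % |
|---|---|---|
| violet | 3.00 | 0.8 |
| violet | 5.00 | 1.7 |
| violet | 8.00 | 3.5 |
| violet | 15.0 | 11.4 |
| violet | 25.0 | 21.9 |
| violet | 40.0 | 31.7 |
| blue | 6.00 | 1.0 |
| blue | 12.0 | 5.3 |
| blue | 20.0 | 11.6 |
| blue | 25.0 | 14.9 |
| blue | 30.0 | 18.6 |
| blue | 40.0 | 25.6 |

(standard deviation of a reading: 0.3 percentage points)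

- given per volume of solution although it is solid: solid substrate
- what was read earlier has a scatter of 0.3 percentage points, one standard deviation
- at the start none of the gas phase is in solution
- at the start none of the solid substrate is in solution

- west: doubling the dissolution coefficient of the solid substrate, all else as stated
- south: doubling the saturation concentration of gas phase, all else as stated
- east: doubling the transfer coefficient of the gas phase, all else as stated
- south-east: doubling the solubility of the solid substrate, all else as stated

- amount of target at 2.0 d, in percent of the solid substrate charged
- the change that raises the amount of target at 2.0 d, in percent of the solid substrate charged most ("none" if none brings more than 2 percentage points) (west / south / east / south-east / none)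
- amount of target at 2.0 d, in percent of the solid substrate charged, after south

My zero of the scale is the flask in which the charge makes no difference to the mM made per hour, that is, zero order in the charge; the percent then simply falls as the charge grows. Blue gains 2.18 mM h⁻¹ between 12.0 h and 40.0 h, and I call this the make rate, the mM of target gained per hour once the lag is past. Violet, from a different charge, gives 2.16 mM h⁻¹ up to 25.0 h, and then it bends. If the bend moves with the charge, it comes at 50.0 h, narrowly later than 48 h. Blue's line puts the lag at 4.69 h, so I commit to 23.6 %.

Your hunch, the forecast, says 23.6 %, level with my figure, with south as the best change and 42 % after it: “Doubling the gas saturation should therefore nearly double the rate”.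

The flask gives 24.0 %. South is the best change, gaining 12 percentage points, and it ends at 35.8 %, which is 6.2 points below the forecast.

    gas phase ⇌ dissolved gas, rate k1*(csat - [dissolved gas]) (kL = 3.40 × 10⁻⁵ s⁻¹)
    starting material + dissolved gas → target (k = 1.80 × 10⁻⁴ M⁻¹ s⁻¹)
    starting material → side product (k = 1.20 × 10⁻⁵ s⁻¹)
    solid substrate ⇌ starting material, rate k4*(cs4 - [starting material]) while solid is left; crystals form when [starting material] > cs4 (solubility = 0.130 M, k = 4.10 × 10⁻⁵ s⁻¹)
    2 dissolved gas → homo dimer (k = 6.00 × 10⁻⁴ M⁻¹ s⁻¹)

Past the same lag, the flask makes 2.21 mM h⁻¹ on average, but south makes 3.31 mM h⁻¹, which is 1.52 times the make rate. The largest single effect among the simulated runs is the drag of the transfer of gas phase to dissolved gas: without it this flask gives 55.5 % in place of 24.0 %. A further part is the loss of dissolved gas to homo dimer: without it this flask gives 41.3 %. That loss runs with the square of [dissolved gas], the target step with its first power.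

For the flask with 0.68 M of solid substrate at the same time, the make rate past the lag gives 13.9 %; the computed result is 14.1 %.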